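## Retrosynthetic overview
- The side chain is cut at C12–C13. A borane made from a 9-vinyl decalin adds syn across methyl but-2-ynoate, which fixes the E-olefin.
- The C9–H/vinyl unit comes from formate hydrogenolysis of a tertiary bis-allylic carbonate, made by vinyl addition to a C9 enone. The 6-OH comes from vinylogous aerobic hydroxylation of the same enone.
- Ring A, the C4 quaternary centre and the C18 carbinol come from one visible-light radical cascade with formaldehyde. It forms the C2–C3 and C4–C18 bonds on a 6-(2-haloethyl)-6-methylcarvone.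
- The C10 quaternary centre comes from two successive enolate alkylations of (S)-carvone. C5 is the only purchased stereocentre and relays to C10, C4, C6 and C9.
- Ring order: ring B is bought and ring A is closed photochemically.

Assumption: operations run in one flask without isolation count as one step, and LiN(i-Pr)2, CH2=CHMgBr and 9-BBN-H are used as bought solutions. Labdane numbering (C1–C20) is used for positions.

## Route

Step 1
Reactants: 1 (S)-(+)-carvone
Product: 3 (5S,6R)-2,6-dimethyl-5-(prop-1-en-2-yl)cyclohex-2-en-1-one (6-methylcarvone; CH3 trans to isopropenyl; minor 6-epimer carried along), via lithium dienolate 2 (not isolated)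
Conditions: LiN(i-Pr)2 (1.05 equiv), THF, −78 °C; MeI, −78 to −20 °C
Reagents that add atoms: iodomethane, CI
Why: Kinetic deprotonation at the only alpha-prime CH2 followed by enolate alkylation gives mainly the trans product, and the new centre becomes planar again in step 2, so the epimer ratio does not matter.

Step 2
Reactants: 3 6-methylcarvone
Product: 5 (5R,6R)-6-(2-bromoethyl)-2,6-dimethyl-5-(prop-1-en-2-yl)cyclohex-2-en-1-one (bromoethyl trans and CH3 cis to isopropenyl), via tetrasubstituted lithium enolate 4 (not isolated)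
Conditions: LiN(i-Pr)2 (1.1 equiv), THF, −78 °C; BrCH2CH2OTf, −78 to −30 °C
Reagents that add atoms: 2-bromoethyl trifluoromethanesulfonate, BrCCOS(=O)(=O)C(F)(F)F
Why: In this enolate alkylation the primary triflate is displaced far faster than bromide, and attack anti to the neighbouring pseudo-axial isopropenyl group sets the quaternary centre (future C10) under control of C5.

Step 3
Reactants: 5 bromoethyl enone
Product: 8 (4aR,5S,8aR)-5-(hydroxymethyl)-2,5,8a-trimethyl-4a,5,6,7,8,8a-hexahydronaphthalen-1(4H)-one (trans-decalin; 9-oxo; C7=C8; equatorial C18H2OH anti to the angular CH3), via primary iodide 6 (not isolated), via alkoxyphosphonium iodide 7 (not isolated)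
Conditions: NaI (1.5 equiv), MeCN, 45 °C, dark, 3 h; then 4CzIPN (3 mol %), i-Pr2NEt (2.5 equiv), PPh3 (1.5 equiv), aq. HCHO (37 %, 40–50 equiv), MeCN (0.02 M), 450 nm LEDs, 20 °C
Reagents that add atoms: formaldehyde, C=O
Why: Proposed new method: a halogen-atom-transfer radical cyclisation–hydroxymethylation cascade in which the alpha-aminoalkyl radical made from i-Pr2NEt by the excited photocatalyst abstracts iodine from 6; the primary C2 radical closes ring A by 6-endo attack on the CH2 terminus of the 1,1-disubstituted isopropenyl group (5-exo closure would build a quaternary carbon in a trans-hydrindane, and pre-organised ring closure should outrun the slow bimolecular capture of a primary radical by HCHO); the nucleophilic tertiary C4 radical then adds to formaldehyde through its equatorial lobe because the axial lobe is screened by the syn-axial C10 methyl, which sets C4 with CH2OH equatorial; PPh3 traps the alkoxy radical so the reversible addition becomes irreversible, the phosphoranyl radical carries the chain by abstracting iodine from 6, and water hydrolyses neopentyl salt 7, which cannot collapse to an iodide; the closest known reaction types are the photocatalytic hydroxymethylation of simple alkyl iodides with formaldehyde and PPh3 and tin-mediated 6-endo cyclisations of 5-substituted hex-5-enyl radicals, which have not been merged or used to build a quaternary stereocentre.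

Step 4
Reactants: 8 bicyclic enone alcohol
Product: 10 (4R,4aR,5S,8aR)-4-hydroxy-5-(hydroxymethyl)-2,5,8a-trimethyl-4a,5,6,7,8,8a-hexahydronaphthalen-1(4H)-one (6-OH equatorial; same face as H5 and C18), via C6 hydroperoxide 9 (not isolated)
Conditions: Cu(OTf)2 (10 mol %), 1,1,3,3-tetramethylguanidine (20 mol %), PPh3 (1.2 equiv), air (1 atm), DMF, 25 °C
Reagents that add atoms: dioxygen, O=O
Why: In this vinylogous aerobic gamma-hydroxylation catalysed by divalent copper, C6–H is the only acidic site because C10 is quaternary; O2 is taken up on the face opposite the two axial methyl groups, PPh3 reduces 9, and equilibration through the dienolate favours the same equatorial carbinol.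

Step 5
Reactants: 10 diol enone
Product: 11 6,18-O-(di-tert-butylsilanediyl) derivative of 10 (seven-membered dioxasilepane)
Conditions: t-Bu2Si(OTf)2 (1.1 equiv), 2,6-lutidine (3 equiv), CH2Cl2, 0 °C
Reagents that add atoms: di-tert-butylsilyl bis(trifluoromethanesulfonate), CC(C)(C)[Si](OS(=O)(=O)C(F)(F)F)(OS(=O)(=O)C(F)(F)F)C(C)(C)C
Why: Silylene protection of a 1,4-diol works here because the two equatorial, peri-related hydroxyls are held close together; one reagent masks both and no stereocentre changes.

Step 6
Reactants: 11 silylene enone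
Product: 13 C9 tertiary bis-allylic methyl carbonate (vinyl on the face of H5; carbonate on the face of C20), via bromomagnesium alkoxide 12 (not isolated)
Conditions: CH2=CHMgBr (1.5 equiv), LaCl3·2LiCl (0.3 equiv), THF, −40 to 0 °C; then ClCO2Me (2 equiv), 0 °C to rt
Reagents that add atoms: vinylmagnesium bromide, C=C[Mg]Br; methyl chloroformate, COC(=O)Cl
Why: Lanthanide-assisted 1,2-addition of a small Grignard reagent to the hindered enone occurs anti to the axial C20 methyl and is followed by in-flask O-acylation; the C9 configuration formed here is erased in step 7.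

Step 7
Reactants: 13 carbonate
Product: 14 9-vinyl decalin (13,14,15,16-tetranor-ent-labda-7,11-diene-6,18-diyl di-tert-butylsilylene; H9 on the face of H5; vinyl equatorial)
Conditions: Pd(OAc)2 (5 mol %), n-Bu3P (5 mol %), HCO2NH4 (3 equiv), THF, 40 °C
Reagents that add atoms: none
Why: In this Tsuji formate hydrogenolysis, zerovalent palladium ionises the carbonate from the open face opposite C20 and hydride passes from palladium to the more substituted allyl terminus C9 on that same face, which leaves a terminal vinyl group, keeps C7=C8 and sets C9.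

Step 8
Reactants: 14 9-vinyl decalin; 15 methyl but-2-ynoate
Product: 17 silylene-protected target (methyl ent-6,18-O-(di-tert-butylsilanediyl)labda-7,13E-dien-15-oate), via primary alkyl-9-BBN 16 (not isolated)
Conditions: 9-BBN-H (1.1 equiv), 1,4-dioxane, 60 °C; then 15 (1.2 equiv), CuOAc (5 mol %), P(OPh)3 (10 mol %), KOt-Bu (5 mol %), t-BuOH (1 equiv), 40 °C
Reagents that add atoms: none
Why: Anti-Markovnikov hydroboration takes only the monosubstituted olefin; conjugate addition of the alkylborane to the alkynoate, catalysed by monovalent copper, is then a syn hydroalkylation that places the new CH2 trans to CO2Me and gives the E-olefin.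

Step 9
Reactants: 17 silylene-protected target
Product: 18 target, methyl (2E)-5-[(1R,4R,4aS,5S,8aS)-4-hydroxy-5-(hydroxymethyl)-2,5,8a-trimethyl-1,4,4a,5,6,7,8,8a-octahydronaphthalen-1-yl]-3-methylpent-2-enoate
Conditions: HF·pyridine, excess pyridine, THF, 0 °C to rt
Reagents that add atoms: none
Why: Buffered fluoride desilylation cleaves both Si–O bonds without ionising the allylic C6 carbinol or touching the ester, and no stereocentre is affected.

## Compound list
1 | (S)-(+)-carvone | CC1=CC[C@@H](CC1=O)C(C)=C | starting material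
2 | lithium cross-conjugated dienolate of 1 (not isolated) | [Li]OC1=C[C@@H](C(C)=C)CC=C1C | intermediate
3 | (5S,6R)-6-methylcarvone | C[C@@H]1[C@@H](C(C)=C)CC=C(C)C1=O | intermediate
4 | tetrasubstituted lithium enolate of 3 (not isolated) | [Li]OC1=C(C)[C@@H](C(C)=C)CC=C1C | intermediate
5 | (5R,6R)-6-(2-bromoethyl)-6-methylcarvone | BrCC[C@]1(C)[C@@H](C(C)=C)CC=C(C)C1=O | intermediate
6 | (5R,6R)-6-(2-iodoethyl)-6-methylcarvone (not isolated) | ICC[C@]1(C)[C@@H](C(C)=C)CC=C(C)C1=O | intermediate
7 | C18 alkoxytriphenylphosphonium iodide (not isolated) | O=C1C(C)=CC[C@@H]2[C@@](C)(CO[P+](c3ccccc3)(c3ccccc3)c3ccccc3)CCC[C@@]12C.[I-] | intermediate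
8 | trans-decalin enone with equatorial C18 carbinol | O=C1C(C)=CC[C@@H]2[C@@](C)(CO)CCC[C@@]12C | intermediate
9 | C6 hydroperoxide of 8 (not isolated) | O=C1C(C)=C[C@@H](OO)[C@@H]2[C@@](C)(CO)CCC[C@@]12C | intermediate
10 | 6,18-dihydroxy enone | O=C1C(C)=C[C@@H](O)[C@@H]2[C@@](C)(CO)CCC[C@@]12C | intermediate
11 | 6,18-O-di-tert-butylsilylene enone | O=C1C(C)=C[C@@H]3[C@@H]2[C@@](C)(CO[Si](C(C)(C)C)(C(C)(C)C)O3)CCC[C@@]12C | intermediate
12 | C9 bromomagnesium alkoxide (not isolated) | C=C[C@@]1(O[Mg]Br)C(C)=C[C@@H]3[C@@H]2[C@@](C)(CO[Si](C(C)(C)C)(C(C)(C)C)O3)CCC[C@@]12C | intermediate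
13 | C9 tertiary bis-allylic methyl carbonate | C=C[C@@]1(OC(=O)OC)C(C)=C[C@@H]3[C@@H]2[C@@](C)(CO[Si](C(C)(C)C)(C(C)(C)C)O3)CCC[C@@]12C | intermediate
14 | 9-vinyl decalin silylene | C=C[C@@H]1C(C)=C[C@@H]3[C@@H]2[C@@](C)(CO[Si](C(C)(C)C)(C(C)(C)C)O3)CCC[C@@]12C | intermediate
15 | methyl but-2-ynoate | CC#CC(=O)OC | starting material
16 | C12 alkyl-9-BBN (not isolated) | C4CC5CCCC(C4)B5CC[C@@H]1C(C)=C[C@@H]3[C@@H]2[C@@](C)(CO[Si](C(C)(C)C)(C(C)(C)C)O3)CCC[C@@]12C | intermediate
17 | silylene-protected target | COC(=O)/C=C(\C)CC[C@@H]1C(C)=C[C@@H]3[C@@H]2[C@@](C)(CO[Si](C(C)(C)C)(C(C)(C)C)O3)CCC[C@@]12C | intermediate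
18 | CNP0149445.1 | COC(=O)/C=C(\C)CC[C@@H]1C(C)=C[C@@H](O)[C@@H]2[C@@](C)(CO)CCC[C@@]12C | target

## Step count and risks
Total steps: 9. Longest linear sequence: 9.

**Step 3 (new cascade).**
- Risks: the C2 radical may be captured by HCHO before ring closure, some 5-exo closure may occur, and the C4 radical may add to the enone of a second molecule. High dilution and a large excess of HCHO are meant to keep all three low.
- Fallback (known chemistry, from 5 back to 8): Finkelstein exchange (NaI, acetone) gives isolated 6. A tin-mediated group-transfer cascade follows (Me3SnSnMe3, PhSO2CH=NOBn, sunlamp, benzene). It closes ring A in the same 6-endo sense and captures the C4 radical with the sulfonyl oxime ether, giving C18 aldoxime O-benzyl ether F1. Oxime exchange (aq. HCHO, HCl, THF) frees neopentyl aldehyde F2. NaBH4 (0.3 equiv, MeOH–CH2Cl2, −78 °C) reduces only the aldehyde and delivers 8.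

**Step 4 (gamma-hydroxylation).**
- Risks: the aligned C6–H lies under two axial methyl groups, so dienolate formation may be slow, and over-oxidation to the enedione is possible.
- Fallback (from 8 back to 10, a stepwise vinylogous Rubottom oxidation): TBSOTf (3 equiv) and Et3N give bis-silyl dienol ether F3. Dimethyldioxirane (acetone, −40 °C) oxidises the terminal C6=C7 bond from the open face and, after mild acid work-up, gives 6-hydroxy enone 18-TBS ether F4. HF·pyridine then gives 10.

**Step 7 (formate hydrogenolysis).**
- Risks: hydride may be delivered to C12 or C7 of the extended allyl system, or elimination to a triene may occur.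
- Fallback (from 11 back to 14, bypassing 13): Ph3P=CH2 (toluene, 80 °C) gives exocyclic diene F5. 9-BBN-H adds only to the 1,1-disubstituted C9=C11 bond, from the face opposite C20, to give C11 alkyl-9-BBN F6. NaOH/H2O2 gives primary alcohol F7. Dess–Martin periodinane gives beta,gamma-unsaturated aldehyde F8. Salt-free Ph3P=CH2 at −78 °C gives 14.

## Further compounds
F1 | step 3 | C18 aldoxime O-benzyl ether | O=C1C(C)=CC[C@@H]2[C@@](C)(/C=N/OCc3ccccc3)CCC[C@@]12C
F2 | step 3 | neopentyl aldehyde | O=C1C(C)=CC[C@@H]2[C@@](C)(C=O)CCC[C@@]12C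
F3 | step 4 | bis-silyl dienol ether | CC(C)(C)[Si](C)(C)OC1=C(C)C=C[C@@H]2[C@@](C)(CO[Si](C)(C)C(C)(C)C)CCC[C@@]12C
F4 | step 4 | 6-hydroxy enone 18-TBS ether | O=C1C(C)=C[C@@H](O)[C@@H]2[C@@](C)(CO[Si](C)(C)C(C)(C)C)CCC[C@@]12C
F5 | step 7 | exocyclic diene | C=C1C(C)=C[C@@H]3[C@@H]2[C@@](C)(CO[Si](C(C)(C)C)(C(C)(C)C)O3)CCC[C@@]12C
F6 | step 7 | C11 alkyl-9-BBN | C4CC5CCCC(C4)B5C[C@@H]1C(C)=C[C@@H]3[C@@H]2[C@@](C)(CO[Si](C(C)(C)C)(C(C)(C)C)O3)CCC[C@@]12C
F7 | step 7 | primary alcohol | OC[C@@H]1C(C)=C[C@@H]3[C@@H]2[C@@](C)(CO[Si](C(C)(C)C)(C(C)(C)C)O3)CCC[C@@]12C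
F8 | step 7 | beta,gamma-unsaturated aldehyde | O=C[C@@H]1C(C)=C[C@@H]3[C@@H]2[C@@](C)(CO[Si](C(C)(C)C)(C(C)(C)C)O3)CCC[C@@]12C
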